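## Retrosynthetic overview

1. Numbering used throughout: C1 (bridgehead with prenyl, next to C8Me2), C2 (C–OMe), C3 (C–benzoyl), C4 (ring C=O), C5 (bridgehead with the lavandulyl CH2), C6 (CH2), C7 (CH–prenyl), C8 (CMe2), C9 (bridging C=O); ring A = C1/C9/C5/C6/C7/C8, ring B = C1/C2/C3/C4/C5/C9.
2. Last disconnection: the C3–benzoyl bond (C3 lithiation of the bicyclic methyl vinylogous ester 26, then BzCl). Key disconnection: the C4–C5 bond of ring B, which leads from 26 back to the monocyclic cyclohex-2-enone 24.
3. Enabling feature of 24: the ring-A enone C9(=O)–C5=C6, flanked on its other side by the already quaternary C1, which carries the C2(OMe)=C3–C4(=O)SEt arm 1,3 to C5. The enone blocks C5 while C1 is substituted twice, brings in the lavandulyl group (α-iodination, Negishi coupling), and after 1,4-hydrosilylation becomes the C5=C9 silyl enol ether that the silver-unmasked C4 acylium ion acylates.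
4. C1–C2 comes from an Effenberger-type C-acylation of a silyl dienol ether with malonyl dichloride (the arm enters trans to the C7 prenyl group, exo series); O-methylation of the β-keto thioester fixes OMe on C2 before C4 becomes a ketone.
5. Ring A is made first (organocatalytic Michael/aldol annulation sets C7; two cuprate β-methylations build C8Me2); ring B is closed in the penultimate step; the lavandulyl stereocentre comes from an Evans deconjugative prenylation.

Key step: step 15

Remark: 5-methylhex-4-enal is taken as a commercial starting material; compounds 20, 24, F1 and F7 are carried as the isomer mixtures named in the list, which later steps make converge.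

## Route

Step 1
Reactants: 1 5-methylhex-4-enal; 2 but-3-en-2-one
Product: 4 (4S)-4-(3-methylbut-2-en-1-yl)cyclohex-2-en-1-one, via keto aldehyde 3 (not isolated)
Conditions: (S)-α,α-diphenylprolinol methyl ether (5 mol%), ethyl 3,4-dihydroxybenzoate (20 mol%), neat, 4 °C; then LiOH (10 mol%), i-PrOH, 23 °C
Reagents that add atoms: none
Why: Enamine-catalysed Michael addition followed by intramolecular aldol condensation (organocatalytic Robinson-type annulation); the enone should add to the enamine face remote from the CPh2(OMe) group, which sets the future C7 as (S) here.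

Step 2
Reactants: 4 (4S)-4-prenylcyclohex-2-en-1-one
Product: 6 (4S)-3-methyl-4-(3-methylbut-2-en-1-yl)cyclohex-2-en-1-one, via lithium enolate 5 (not isolated)
Conditions: Me2CuLi, Et2O, −78 → −40 °C; then PhS(Cl)=N-t-Bu, THF, −78 °C → rt
Reagents that add atoms: lithium dimethylcuprate, [Li+].C[Cu-]C
Why: Gilman conjugate addition anti to the C4 side chain followed by Mukaiyama dehydrogenation of the enolate in the same flask amounts to a β-methylation of the enone; the transient C3 stereocentre is erased and C4 is untouched.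

Step 3
Reactants: 6 (4S)-3-methyl-4-prenylcyclohex-2-en-1-one
Product: 7 (4S)-3,3-dimethyl-4-(3-methylbut-2-en-1-yl)cyclohexan-1-one
Conditions: Me2CuLi, BF3·OEt2, Et2O, −78 → −30 °C; aq. NH4Cl
Reagents that add atoms: lithium dimethylcuprate, [Li+].C[Cu-]C
Why: Lewis-acid-accelerated cuprate conjugate addition to the β,β-disubstituted enone should create the gem-dimethyl carbon (C8) without forming a new stereocentre.

Step 4
Reactants: 7 (4S)-3,3-dimethyl-4-prenylcyclohexan-1-one
Product: 9 (4R)-5,5-dimethyl-4-(3-methylbut-2-en-1-yl)cyclohex-2-en-1-one, via kinetic lithium enolate 8 (not isolated)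
Conditions: LDA, THF, −78 °C; then PhS(Cl)=N-t-Bu, −78 °C
Reagents that add atoms: none
Why: Kinetic deprotonation takes the CH2 remote from the gem-dimethyl group and Mukaiyama dehydrogenation can only desaturate that side (the other α-carbon has no β-hydrogen), which gives the enone that will block C5 (CIP label changes, configuration unchanged).

Step 5
Reactants: 9 (4R)-5,5-dimethyl-4-prenylcyclohex-2-en-1-one
Product: 10 (4R)-2-iodo-5,5-dimethyl-4-(3-methylbut-2-en-1-yl)cyclohex-2-en-1-one
Conditions: I2, pyridine/CH2Cl2 (1:1), 0 °C → rt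
Reagents that add atoms: iodine, II
Why: α-Iodination of a β-unsubstituted enone by the pyridine addition / enolate iodination / E1cB sequence (Baylis–Hillman-type) is selective for the enone α-carbon and should leave the trisubstituted alkene alone.

Step 6
Reactants: 11 (4S)-4-benzyl-1,3-oxazolidin-2-one
Product: 12 (4S)-4-benzyl-3-(3-methylbut-2-enoyl)-1,3-oxazolidin-2-one
Conditions: 3-methylbut-2-enoyl chloride, Et3N, DMAP (cat.), CH2Cl2, 0 °C → rt
Reagents that add atoms: 3-methylbut-2-enoyl chloride, CC(C)=CC(Cl)=O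
Why: DMAP-catalysed N-acylation of the Evans auxiliary with an acid chloride.

Step 7
Reactants: 12 N-senecioyl oxazolidinone
Product: 14 (4S)-4-benzyl-3-[(2S)-5-methyl-2-(prop-1-en-2-yl)hex-4-enoyl]-1,3-oxazolidin-2-one, via sodium Z-dienolate 13 (not isolated)
Conditions: NaHMDS, THF, −78 °C; then prenyl bromide, −78 → −40 °C
Reagents that add atoms: 1-bromo-3-methylbut-2-ene, CC(C)=CCBr
Why: Deconjugative Evans alkylation: the chelated Z(O)-dienolate should be alkylated at Cα on the face opposite the benzyl group, which sets the lavandulyl stereocentre.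

Step 8
Reactants: 14 alkylated imide
Product: 15 (S)-lavandulol
Conditions: LiBH4, MeOH (1.1 equiv), Et2O, 0 °C; aq. NaOH
Reagents that add atoms: none
Why: Reductive cleavage of the N-acyl oxazolidinone with LiBH4 should give the primary alcohol without epimerising the β,γ-unsaturated stereocentre.

Step 9
Reactants: 15 (S)-lavandulol
Product: 16 (S)-lavandulyl iodide
Conditions: I2, PPh3, imidazole, CH2Cl2, 0 °C
Reagents that add atoms: iodine, II
Why: Appel-type iodination occurs by SN2 at the primary carbon, so the adjacent stereocentre is not involved.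

Step 10
Reactants: 16 (S)-lavandulyl iodide; 10 (4R)-2-iodo-5,5-dimethyl-4-prenylcyclohex-2-en-1-one
Product: 18 (4R)-5,5-dimethyl-4-(3-methylbut-2-en-1-yl)-2-[(2R)-5-methyl-2-(prop-1-en-2-yl)hex-4-en-1-yl]cyclohex-2-en-1-one, via lavandulylzinc iodide 17 (not isolated)
Conditions: Zn dust (activated), LiCl, THF, 35 °C; then 10, Pd2(dba)3 (2.5 mol%), SPhos (10 mol%), THF/NMP, 25 °C
Reagents that add atoms: none
Why: Zinc insertion into the primary iodide and Negishi sp3–sp2 coupling with the α-iodoenone should attach the lavandulyl group to the future C5 with both stereocentres untouched (the side-chain CIP label changes from S to R, the configuration does not).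

Step 11
Reactants: 18 α-lavandulyl enone
Product: 20 (4R,6S)-5,5-dimethyl-4,6-bis(3-methylbut-2-en-1-yl)-2-[(2R)-5-methyl-2-(prop-1-en-2-yl)hex-4-en-1-yl]cyclohex-2-en-1-one, via lithium dienolate 19 (not isolated)
Conditions: LDA, THF, −78 °C; then prenyl bromide, −78 → 0 °C
Reagents that add atoms: 1-bromo-3-methylbut-2-ene, CC(C)=CCBr
Why: Kinetic α′-enolate alkylation of a cyclohexenone; the C5=C6 double bond leaves only the future C1 available, and the new stereocentre (trans expected) is erased in step 12.

Step 12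
Reactants: 20 α′-prenyl enone
Product: 21 trimethylsilyl dienol ether of 20
Conditions: LDA, TMSCl (internal quench), THF, −78 °C; pentane, filtration
Reagents that add atoms: chlorotrimethylsilane, C[Si](C)(C)Cl
Why: Kinetic α′-deprotonation with in situ O-silylation should give the 2-silyloxy-1,3-diene whose only nucleophilic carbon is the future C1.

Step 13
Reactants: 21 silyl dienol ether
Product: 23 S-ethyl β-keto thioester with quaternary C1, via keto acid chloride 22 (not isolated)
Conditions: malonyl dichloride, CH2Cl2, −20 °C; then EtSH, pyridine, −20 → 0 °C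
Reagents that add atoms: malonyl dichloride, O=C(Cl)CC(Cl)=O; ethanethiol, CCS
Why: Effenberger-type C-acylation of the silyl enol ether (the first C–C bond of the Effenberger annulation) should build quaternary C1 with the acyl group entering anti to the pseudoaxial C8 methyl, that is trans to the C7 prenyl group; C5 is an enone sp2 carbon, so the second acylation cannot follow and the acid chloride is intercepted as the thioester.

Step 14
Reactants: 23 β-keto thioester
Product: 24 S-ethyl β-methoxy thioacrylate (E/Z mixture)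
Conditions: TMSCHN2, MeOH/toluene (1:4), 0 °C → rt
Reagents that add atoms: (trimethylsilyl)diazomethane, C[Si](C)(C)C=[N+]=[N-]
Why: O-Methylation of the enolised β-keto thioester under neutral conditions (no enolate that could add to the enone) places the methoxy group on C2 before C4 is a ketone, so the regiochemistry of the final enol ether is fixed by construction.

Step 15
Reactants: 24 S-ethyl β-methoxy thioacrylate enone
Product: 26 (1R,5S,7R)-2-methoxy-8,8-dimethyl-1,7-bis(3-methylbut-2-en-1-yl)-5-[(2R)-5-methyl-2-(prop-1-en-2-yl)hex-4-en-1-yl]bicyclo[3.3.1]non-2-ene-4,9-dione, via silyl enol ether 25 (not isolated)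
Conditions: [(Ph3P)CuH]6 (5 mol%), PhMe2SiH, toluene, 23 °C; then AgOTf, 2,6-di-tert-butyl-4-methylpyridine, CH2Cl2, 0 → 23 °C
Reagents that add atoms: none
Why: Proposed new method: Stryker's reagent should deliver hydride to C6 of the ring-A enone and the copper enolate is silylated by PhMe2SiH to the tetrasubstituted C5=C9 silyl enol ether 25 (C1 is quaternary, so no other enol ether can form); AgOTf then removes ethanethiolate from the thioester, and the β-methoxy acylium ion, whose ketene–oxocarbenium resonance form has a C2–C3 single bond so that E and Z arms interconvert, is attacked at C4 by C5, after which loss of PhMe2SiOTf gives the C9 ketone. The closest known reaction types are the ring-closing C-acylation of the Effenberger annulation (enol ether plus acid chloride at this same bond), Mukaiyama C-acylation of silyl enol ethers, copper hydride-catalysed conjugate hydrosilylation of enones and silver(I) activation of thioesters. Ring B (C1–C2–C3–C4–C5–C9) closes in a 6-(enolendo)-exo-dig mode. The only new stereocentre, C5, is controlled by quaternary C1: the three-carbon arm is axial on C1 and can bond only to the same face of C5 (1,3-diaxial bridge), and because the arm is trans to the C7 prenyl group the ring-A chair keeps that group equatorial (exo). The step needs 1,4- over 1,2-reduction with the other alkenes and the thioacrylate left alone (copper hydride is selective for the enone; the β-methoxy thioacrylate is a deactivated vinylogous thiocarbonate), C- over O-acylation (the enol oxygen is silylated, as in the Effenberger reaction) and convergence of both double-bond isomers of 24 (secured by the acylium ion).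

Step 16
Reactants: 26 bicyclic methyl vinylogous ester
Product: 28 (1R,5R,7R)-3-benzoyl-2-methoxy-8,8-dimethyl-1,7-bis(3-methylbut-2-en-1-yl)-5-[(2R)-5-methyl-2-(prop-1-en-2-yl)hex-4-en-1-yl]bicyclo[3.3.1]non-2-ene-4,9-dione, via C3-lithio vinylogous ester 27 (not isolated)
Conditions: LiTMP, THF, −78 °C; then BzCl, −78 → −40 °C
Reagents that add atoms: benzoyl chloride, O=C(Cl)c1ccccc1
Why: Directed C3 lithiation of the β-methoxy enone (the only kinetically acidic C–H, both bridgeheads being quaternary) and acylation with benzoyl chloride, a known operation on bicyclo[3.3.1]nonane methyl vinylogous esters; no stereocentre is touched.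

## Compound list

1 | 5-methylhex-4-enal | CC(C)=CCCC=O | starting material
2 | but-3-en-2-one | CC(=O)C=C | starting material
3 | (2S)-2-(3-methylbut-2-en-1-yl)-5-oxohexanal | O=C[C@H](CC=C(C)C)CCC(C)=O | intermediate (not isolated)
4 | (4S)-4-(3-methylbut-2-en-1-yl)cyclohex-2-en-1-one | O=C1C=C[C@H](CC=C(C)C)CC1 | intermediate
5 | lithium (3S,4S)-3-methyl-4-(3-methylbut-2-en-1-yl)cyclohex-1-en-1-olate | [Li+].[O-]C1=C[C@@H](C)[C@H](CC=C(C)C)CC1 | intermediate (not isolated)
6 | (4S)-3-methyl-4-(3-methylbut-2-en-1-yl)cyclohex-2-en-1-one | O=C1C=C(C)[C@H](CC=C(C)C)CC1 | intermediate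
7 | (4S)-3,3-dimethyl-4-(3-methylbut-2-en-1-yl)cyclohexan-1-one | O=C1CC(C)(C)[C@H](CC=C(C)C)CC1 | intermediate
8 | lithium (4R)-5,5-dimethyl-4-(3-methylbut-2-en-1-yl)cyclohex-1-en-1-olate | [Li+].[O-]C1=CC[C@@H](CC=C(C)C)C(C)(C)C1 | intermediate (not isolated)
9 | (4R)-5,5-dimethyl-4-(3-methylbut-2-en-1-yl)cyclohex-2-en-1-one | O=C1C=C[C@@H](CC=C(C)C)C(C)(C)C1 | intermediate
10 | (4R)-2-iodo-5,5-dimethyl-4-(3-methylbut-2-en-1-yl)cyclohex-2-en-1-one | O=C1C(I)=C[C@@H](CC=C(C)C)C(C)(C)C1 | intermediate
11 | (4S)-4-benzyl-1,3-oxazolidin-2-one | O=C1N[C@@H](Cc2ccccc2)CO1 | starting material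
12 | (4S)-4-benzyl-3-(3-methylbut-2-enoyl)-1,3-oxazolidin-2-one | CC(C)=CC(=O)N1[C@@H](Cc2ccccc2)COC1=O | intermediate
13 | sodium (Z)-dienolate of 12 | [Na+].[O-]/C(=C\C(C)=C)N1[C@@H](Cc2ccccc2)COC1=O | intermediate (not isolated)
14 | (4S)-4-benzyl-3-[(2S)-5-methyl-2-(prop-1-en-2-yl)hex-4-enoyl]-1,3-oxazolidin-2-one | C=C(C)[C@H](CC=C(C)C)C(=O)N1[C@@H](Cc2ccccc2)COC1=O | intermediate
15 | (S)-lavandulol, (2S)-5-methyl-2-(prop-1-en-2-yl)hex-4-en-1-ol | C=C(C)[C@H](CC=C(C)C)CO | intermediate
16 | (S)-lavandulyl iodide, (3S)-3-(iodomethyl)-2,6-dimethylhepta-1,5-diene | C=C(C)[C@H](CC=C(C)C)CI | intermediate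
17 | (S)-lavandulylzinc iodide | C=C(C)[C@H](CC=C(C)C)C[Zn]I | intermediate (not isolated)
18 | (4R)-5,5-dimethyl-4-(3-methylbut-2-en-1-yl)-2-[(2R)-5-methyl-2-(prop-1-en-2-yl)hex-4-en-1-yl]cyclohex-2-en-1-one | C=C(C)[C@H](CC=C(C)C)CC1=C[C@@H](CC=C(C)C)C(C)(C)CC1=O | intermediate
19 | lithium cross-conjugated dienolate of 18 | C=C(C)[C@H](CC=C(C)C)CC1=C[C@@H](CC=C(C)C)C(C)(C)C=C1[O-].[Li+] | intermediate (not isolated)
20 | (4R,6S)-5,5-dimethyl-4,6-bis(3-methylbut-2-en-1-yl)-2-[(2R)-5-methyl-2-(prop-1-en-2-yl)hex-4-en-1-yl]cyclohex-2-en-1-one (expected major epimer; C6 is erased in step 12) | C=C(C)[C@H](CC=C(C)C)CC1=C[C@@H](CC=C(C)C)C(C)(C)[C@H](CC=C(C)C)C1=O | intermediate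
21 | trimethyl({(4R)-3,3-dimethyl-2,4-bis(3-methylbut-2-en-1-yl)-6-[(2R)-5-methyl-2-(prop-1-en-2-yl)hex-4-en-1-yl]cyclohexa-1,5-dien-1-yl}oxy)silane | C=C(C)[C@H](CC=C(C)C)CC1=C[C@@H](CC=C(C)C)C(C)(C)C(CC=C(C)C)=C1O[Si](C)(C)C | intermediate
22 | 3-{(1R,5R)-6,6-dimethyl-1,5-bis(3-methylbut-2-en-1-yl)-3-[(2R)-5-methyl-2-(prop-1-en-2-yl)hex-4-en-1-yl]-2-oxocyclohex-3-en-1-yl}-3-oxopropanoyl chloride | C=C(C)[C@H](CC=C(C)C)CC1=C[C@@H](CC=C(C)C)C(C)(C)[C@](CC=C(C)C)(C(=O)CC(Cl)=O)C1=O | intermediate (not isolated)
23 | S-ethyl 3-{(1R,5R)-6,6-dimethyl-1,5-bis(3-methylbut-2-en-1-yl)-3-[(2R)-5-methyl-2-(prop-1-en-2-yl)hex-4-en-1-yl]-2-oxocyclohex-3-en-1-yl}-3-oxopropanethioate | C=C(C)[C@H](CC=C(C)C)CC1=C[C@@H](CC=C(C)C)C(C)(C)[C@](CC=C(C)C)(C(=O)CC(=O)SCC)C1=O | intermediate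
24 | S-ethyl 3-methoxy-3-{(1R,5R)-6,6-dimethyl-1,5-bis(3-methylbut-2-en-1-yl)-3-[(2R)-5-methyl-2-(prop-1-en-2-yl)hex-4-en-1-yl]-2-oxocyclohex-3-en-1-yl}prop-2-enethioate (E/Z mixture, geometry left open) | C=C(C)[C@H](CC=C(C)C)CC1=C[C@@H](CC=C(C)C)C(C)(C)[C@](CC=C(C)C)(C(OC)=CC(=O)SCC)C1=O | intermediate
25 | C5=C9 dimethylphenylsilyl enol ether of 1,4-reduced 24 (1R,5R in ring numbering from the quaternary carbon; E/Z mixture) | C=C(C)[C@H](CC=C(C)C)CC1=C(O[Si](C)(C)c2ccccc2)[C@@](CC=C(C)C)(C(OC)=CC(=O)SCC)C(C)(C)[C@H](CC=C(C)C)C1 | intermediate (not isolated)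
26 | (1R,5S,7R)-2-methoxy-8,8-dimethyl-1,7-bis(3-methylbut-2-en-1-yl)-5-[(2R)-5-methyl-2-(prop-1-en-2-yl)hex-4-en-1-yl]bicyclo[3.3.1]non-2-ene-4,9-dione | C=C(C)[C@H](CC=C(C)C)C[C@@]12C[C@@H](CC=C(C)C)C(C)(C)[C@@](CC=C(C)C)(C1=O)C(OC)=CC2=O | intermediate
27 | 3-lithio derivative of 26 | C=C(C)[C@H](CC=C(C)C)C[C@@]12C[C@@H](CC=C(C)C)C(C)(C)[C@@](CC=C(C)C)(C1=O)C(OC)=C([Li])C2=O | intermediate (not isolated)
28 | CNP0385193.1, (1R,5R,7R)-3-benzoyl-2-methoxy-8,8-dimethyl-1,7-bis(3-methylbut-2-en-1-yl)-5-[(2R)-5-methyl-2-(prop-1-en-2-yl)hex-4-en-1-yl]bicyclo[3.3.1]non-2-ene-4,9-dione | C=C(C)[C@H](CC=C(C)C)C[C@@]12C[C@@H](CC=C(C)C)C(C)(C)[C@@](CC=C(C)C)(C1=O)C(OC)=C(C(=O)c1ccccc1)C2=O | target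

## Step count and risks

Total step count: 16. Longest linear sequence: 12 steps (steps 1–5 and 10–16); the lavandulyl branch (steps 6–9) joins at step 10.

Steps most likely to fail:

1. Step 15 (Proposed new method). What may go wrong: sluggish or unselective conjugate hydrosilylation of the hindered enone, O- instead of C-acylation, or capture of the acylium ion by a prenyl double bond. The fallback sets out from 24 and comes back at 26. The silyl enol ether 25 would be protodesilylated (TBAF, AcOH, THF, 0 °C) to the saturated keto thioester F1 (C5 epimers, E/Z mixture). Triplet-sensitised irradiation (thioxanthone, 405 nm, MeCN) would then enrich the (E)-thioacrylate F2, in which the thioester is cis to C1. KHMDS (THF, −78 → 0 °C) would close ring B by a conventional anionic thioester Claisen (Dieckmann-type) acylation of the C5 enolate, which makes both C5 epimers converge on 26; recovered Z material would be irradiated again.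

2. Step 13. What may go wrong: O-acylation or no reaction at the congested C1 (vicinal quaternary carbons), or erosion of facial selectivity. The fallback sets out from 21 and comes back at 23, and builds C1–C2 with a small cationic electrophile. Mukaiyama reaction of 21 with trimethyl orthoformate (BF3·OEt2, CH2Cl2, −78 °C) would give the dimethyl acetal F3. Mild hydrolysis (PPTS, acetone/H2O) would give the non-enolisable aldehyde F4. Aldol addition of the lithium enolate of S-ethyl thioacetate (LDA, THF, −78 °C) would give the β-hydroxy thioester F5, and Dess–Martin oxidation would deliver 23.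

3. Step 10. What may go wrong: slow transmetallation or β-hydride elimination of the β-branched alkylzinc, and protodeiodination of the iodoenone. The fallback sets out from 9 (with 15) and comes back at 18, and uses enolate alkylation instead of cross-coupling. Alcohol 15 would be converted into (S)-lavandulyl triflate F6 (Tf2O, 2,6-lutidine, CH2Cl2, −78 °C). Conjugate reduction of 9 with L-Selectride (THF, −78 °C) and alkylation of the resulting enolate with F6 would give the saturated 2-lavandulyl ketone F7 (epimer mixture). IBX dehydrogenation (DMSO, 65 °C), possible only on the side that carries a β-hydrogen, would give 18.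

## Further compounds

F1 | step 15 | S-ethyl 3-methoxy-3-{(1R)-...-2-oxocyclohexyl}prop-2-enethioate, the 1,4-reduced form of 24 (C5 epimers, E/Z mixture) | C=C(C)[C@H](CC=C(C)C)CC1C[C@@H](CC=C(C)C)C(C)(C)[C@](CC=C(C)C)(C(OC)=CC(=O)SCC)C1=O
F2 | step 15 | (E)-isomer of F1 (thioester cis to the quaternary ring carbon) | C=C(C)[C@H](CC=C(C)C)CC1C[C@@H](CC=C(C)C)C(C)(C)[C@](CC=C(C)C)(/C(OC)=C\C(=O)SCC)C1=O
F3 | step 13 | (4R,6R)-6-(dimethoxymethyl)-5,5-dimethyl-4,6-bis(3-methylbut-2-en-1-yl)-2-[(2R)-5-methyl-2-(prop-1-en-2-yl)hex-4-en-1-yl]cyclohex-2-en-1-one | C=C(C)[C@H](CC=C(C)C)CC1=C[C@@H](CC=C(C)C)C(C)(C)[C@](CC=C(C)C)(C(OC)OC)C1=O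
F4 | step 13 | aldehyde from F3 (C1 carbaldehyde on the enone) | C=C(C)[C@H](CC=C(C)C)CC1=C[C@@H](CC=C(C)C)C(C)(C)[C@](CC=C(C)C)(C=O)C1=O
F5 | step 13 | S-ethyl 3-hydroxy-3-(ring) propanethioate, the aldol from F4 (carbinol epimers) | C=C(C)[C@H](CC=C(C)C)CC1=C[C@@H](CC=C(C)C)C(C)(C)[C@](CC=C(C)C)(C(O)CC(=O)SCC)C1=O
F6 | step 10 | (S)-lavandulyl trifluoromethanesulfonate | C=C(C)[C@H](CC=C(C)C)COS(=O)(=O)C(F)(F)F
F7 | step 10 | (4R)-5,5-dimethyl-4-(3-methylbut-2-en-1-yl)-2-[(2R)-5-methyl-2-(prop-1-en-2-yl)hex-4-en-1-yl]cyclohexan-1-one (C2 epimers) | C=C(C)[C@H](CC=C(C)C)CC1C[C@@H](CC=C(C)C)C(C)(C)CC1=O
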